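## Analysis of the target

Target 14 is 3,4,5-tribromo-2-(2,4-dibromophenoxy)-6-methoxyphenol, two benzene rings joined by one ether oxygen, with no stereocentre and no further ring. Ring A is fully substituted: numbered so that C1 carries the methoxy group, C2 the free hydroxyl and C3 the ether oxygen, its carbons C4, C5 and C6 each carry bromine, while ring B is attached to that oxygen through C1' and has bromine at C2' and C4'. The sensitive groups are five aryl C–Br bonds, which rule out zerovalent transition metals and alkyllithium reagents late in the route, and an electron-rich phenol that is easily oxidized. Because the C2 hydroxyl and the C2' bromine both sit ortho to the ether oxygen, hot base or a salt such as CuI could close a dibenzo-1,4-dioxin by intramolecular displacement at C2'. The synthesis is hard because the central O–C1' bond is flanked by substituents on both sides and must be made without a metal that inserts into C–Br, because three neighbouring oxygens on ring A must become three different groups, and because bromination must stop at three on ring A and two on ring B. The strategy rests on the C1–C2–C3 oxygen triad: C1 and C3 with their oxygens are the two carbonyl groups of cyclohexane-1,3-dione 3, and C2 is the acidic carbon between them, which can hold iodine first and the hydroxyl later. C4, C5 and C6 are then the three methylene carbons of 3, which after aromatization are CH positions each ortho or para to an oxygen.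

## Retrosynthetic reasoning

14 ⇒ 13. The three C–Br bonds at C4, C5 and C6 are cut first. In 13 each of these positions is ortho or para to an oxygen (C5 para to the hydroxyl, C4 and C6 ortho or para to the two ethers), while ring B has only C6' free and is deactivated by its two bromines. Placing this step last means every earlier intermediate carries only the two ring B bromines, so the organomagnesium chemistry at C2 has to distinguish iodine from two bromines and not from five. The forward reaction is an exhaustive electrophilic bromination that must stop at ring A.

13 ⇒ 10. The C2–O bond is cut and replaced by C2–I. Iodine is what the key step leaves on C2, and it is the one halogen that exchanges with magnesium at low temperature beside aryl bromides. The forward reaction is exchange to 11, capture on boron to give 12, and an oxidative shift of the aryl group from boron to oxygen.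

10 ⇒ 9. The O–CH3 bond is cut. In 9 the C1 oxygen is the only free hydroxyl, since the C3 oxygen already carries ring B and C2 still carries iodine. Methylation therefore needs no selectivity, and this is the point at which the three oxygens of ring A become different.

9 ⇒ 5. Two hydrogens are put back, taking ring A one oxidation level down. Phenol 9 is the enol tautomer of dienone 8, which comes from enone 5 by introducing the C5–C6 double bond. This is done through selenide 6 and its selenoxide 7, not through a metal-catalysed dehydrogenation, because a zerovalent metal would insert into the C2–I bond.

5 ⇒ 4. The O–C1' bond is cut; this is the key disconnection. The aryl group returns from oxygen to iodine, giving the zwitterionic ylide 4 in which ring B is already held next to the oxygen it has to reach. The forward reaction is a thermal 1,4-shift of the aryl group from iodine to oxygen, which forms the hindered diaryl ether bond without base, metal or an external nucleophile.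

4 ⇒ 2 + 3. The C2–I bond is cut. Dione 3 is acidic at C2 and condenses there with the trivalent iodine compound 2; its symmetry removes any question of which oxygen is arylated later.

2 ⇒ 1. The two I–O bonds are cut; 2 is the peracid oxidation product of aryl iodide 1, which already holds both ring B bromines in their final positions relative to C1'.

## Alternatives that were turned down

Alternative 1: Ring A would be assembled from acyclic pieces by cutting C1–C6 and C3–C4. In the forward direction the ketone 1-(2,4-dibromophenoxy)-3-methoxypropan-2-one A1 would condense at both α-carbons with 2-bromopropanedial A2 under base, and the ring so closed would tautomerize to the phenol 4-bromo-2-(2,4-dibromophenoxy)-6-methoxyphenol A3.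
- For: A1 comes from 2,4-dibromophenol A4 by simple O-alkylation at an sp3 carbon, so the diaryl ether oxygen is in place without any arylation, and one ring-forming operation sets the hydroxyl, both ethers and the C5 bromine of A3. If the condensation worked, the route would be about half as long as the chosen one, and on step economy it is stronger.
- Against: this double aldol ring synthesis is dependable when the dialdehyde carries a nitro group that stabilizes its anion. A2 under base is an α-halo-1,3-dialdehyde, open to substitution and cleavage at the C–Br carbon. A1 has two different α-methylenes that must both react, and α-aryloxy ketones self-condense. A3 would still need bromine at C4 and C6, positions activated only by the ethers.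
- Comparison: the chosen strategy is longer, but its key step belongs to a known reaction class and the site of reaction is fixed by the substrate.

Alternative 2: Ring B would be disconnected at C1'–C2' and C5'–C6'. The ynol ether 1-(ethynyloxy)-3-methoxy-2-(methoxymethoxy)benzene A5 would add across C3 and C6 of the pyrone 3,5-dibromo-2H-pyran-2-one A6 in a [4+2] cycloaddition. Decarboxylative opening of the bridged lactone would then give the arene 2,4-dibromo-1-[3-methoxy-2-(methoxymethoxy)phenoxy]benzene A7.
- For: the polarity matches, since the nucleophilic terminal carbon of A5 should bond to C6 of A6 and so place the oxygen next to the C3 bromine. The two ring B bromines come from A6 and cannot be miscounted. On that point it is stronger than the chosen route, which relies on the deactivation of ring B in the last step.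
- Against: an aryl ethynyl ether such as A5 takes several steps to make from a phenol and is prone to hydration and oligomerization, yet the cycloaddition needs heat. The phenol behind A5 is a 1,2,3-trioxygenated benzene with three differently substituted oxygens, which is the very problem the dione solves. After A7 the acetal must still be removed and ring A tribrominated.
- Comparison: it is at least as long as the chosen route and has a more fragile key intermediate. The chosen route offers cheap bulk starting materials and a precursor that is a zwitterionic solid made in two steps.

Alternative 3: The C3–O bond would be formed by nucleophilic aromatic substitution and the C2 hydroxyl derived from a formyl group. The phenol A4 would displace fluoride from 2-fluoro-6-methoxybenzaldehyde A8 to give 2-(2,4-dibromophenoxy)-6-methoxybenzaldehyde A9. A Dakin-type oxidation of A9 with alkaline peroxide would move C2 from the formyl carbon to oxygen, and hydrolysis of the formate would give 2-(2,4-dibromophenoxy)-6-methoxyphenol A10; A10 is the same compound as 13.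
- For: A10 is reached in two steps, where the chosen route needs seven to arrive at 13, and the reaction types are all standard. On step economy and precedent it is clearly stronger than the chosen route.
- Against: the phenoxide of A4 is hindered and weakly basic, and the fluoride of A8 is activated by a single ortho formyl group. The substitution therefore needs a hot dipolar solvent with carbonate, conditions under which an aldehyde can degrade. The formyl-to-hydroxyl oxidation of A9, a benzaldehyde without a free ortho or para hydroxyl, depends on the aryl group migrating in preference to hydride. The C1 oxygen of A10 is methylated from the outset, so the three ring A bromines can only be introduced together at the end.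
- Comparison: the chosen strategy forms the ether bond intramolecularly under neutral conditions. It also passes through phenol 9 with the C1 oxygen still free, which opens a second, phenol-directed order of bromination (the fallback to step 8), and it leaves iodine on C2 as a handle.

Key step: step 3

Remark on numbering: ring A is numbered C1 (methoxy), C2 (hydroxyl), C3 (aryloxy), C4–C6 (bromine) in every intermediate, also before aromatization, so the carbonyl carbon of 5 is C1 and its methylene carbons are C4, C5 and C6.

## Route

Step 1
Reactants: 1 2,4-dibromo-1-iodobenzene
Product: 2 2,4-dibromo-1-(diacetoxyiodo)benzene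
Conditions: mCPBA, AcOH, 50 °C
Reagents that add atoms: acetic acid, CC(=O)O
Why: Peracid oxidation of an aryl iodide to the trivalent iodine level, with the iodosyl intermediate taken up by two molecules of acetic acid as the (diacetoxyiodo)arene; aryl bromides are inert to peracids.

Step 2
Reactants: 2 2,4-dibromo-1-(diacetoxyiodo)benzene; 3 cyclohexane-1,3-dione
Product: 4 2-[(2,4-dibromophenyl)iodonio]-3-oxocyclohex-1-en-1-olate
Conditions: KOH, MeOH, −10 → 0 °C
Reagents that add atoms: none
Why: Standard preparation of an aryliodonium ylide of a cyclic 1,3-dione, in which the C2 enolate of 3 displaces acetate from iodine and a second equivalent of base removes the remaining C2 proton; the zwitterion is stabilized by delocalization over both carbonyl groups and should be kept cold and dark and used promptly.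

Step 3
Reactants: 4 2-[(2,4-dibromophenyl)iodonio]-3-oxocyclohex-1-en-1-olate
Product: 5 3-(2,4-dibromophenoxy)-2-iodocyclohex-2-en-1-one
Conditions: MeCN, reflux, N2, dark
Reagents that add atoms: none
Why: In ylide 4 the enolate oxygen sits next to the trivalent iodine that carries the aryl ligand, so on heating the oxygen can bond to the ipso carbon C1' through a five-membered cyclic transition state while the C1'–I bond breaks; this is an intramolecular ligand coupling that ends with monovalent iodine on C2. The closest known reaction type is the thermal 1,4-shift of the aryl group from iodine to oxygen in aryliodonium ylides of cyclic 1,3-diones, which delivers 3-aryloxy-2-iodoenones. One O–C bond is made, no ring is closed and no stereocentre arises. The step needs the aryl shift to be faster than fragmentation of the ylide into 1 and a carbene-type species; the two bromines withdraw electron density from ring B and so ease the build-up of negative charge at C1' in the transition state, and an aprotic solvent free of metal salts and nucleophiles shuts off the catalysed and solvolytic decomposition paths. No choice of site arises: the two oxygens of 4 are equivalent by symmetry, only an oxygen flanking the iodine-bearing carbon lies within reach of the aryl ligand, and the iodine has no carbon other than C2 to remain on. The C–Br bonds survive because nothing in the flask can insert into them.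

Step 4
Reactants: 5 3-(2,4-dibromophenoxy)-2-iodocyclohex-2-en-1-one
Product: 6 3-(2,4-dibromophenoxy)-2-iodo-6-(phenylselanyl)cyclohex-2-en-1-one (racemic)
Conditions: LiN(SiMe3)2, THF, −78 °C; PhSeCl, −78 °C
Reagents that add atoms: benzeneselenenyl chloride, Cl[Se]c1ccccc1
Why: Kinetic α′-deprotonation of the vinylogous ester at C6 with a hindered amide and α-selenenylation of the lithium enolate; the C6 stereocentre is formed without control and is removed in step 5, and selenenylation at C4 instead would lead to the same phenol after elimination.

Step 5
Reactants: 6 3-(2,4-dibromophenoxy)-2-iodo-6-(phenylselanyl)cyclohex-2-en-1-one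
Product: 9 3-(2,4-dibromophenoxy)-2-iodophenol, via selenoxide 7 (not isolated), via cyclohexa-2,5-dienone 8 (not isolated)
Conditions: H2O2 (30 %, excess), pyridine, CH2Cl2, 0 °C → rt
Reagents that add atoms: none
Why: Oxidation of the selenide to selenoxide 7 and syn-elimination with a C5 hydrogen (selenoxide elimination) give dienone 8, the keto tautomer of a phenol, which aromatizes at once; pyridine buffers the selenium acids, and the vinyl iodide, the aryl ether and the aryl bromides are inert to cold peroxide.

Step 6
Reactants: 9 3-(2,4-dibromophenoxy)-2-iodophenol
Product: 10 2,4-dibromo-1-(2-iodo-3-methoxyphenoxy)benzene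
Conditions: MeI, K2CO3, DMF, rt
Reagents that add atoms: iodomethane, CI
Why: Williamson O-methylation of the only hydroxyl present; in 9 the hydroxyl is meta to the aryloxy group, so the phenoxide cannot displace the C2' bromide.

Step 7
Reactants: 10 2,4-dibromo-1-(2-iodo-3-methoxyphenoxy)benzene
Product: 13 2-(2,4-dibromophenoxy)-6-methoxyphenol, via arylmagnesium chloride 11 (not isolated), via dimethyl arylboronate 12 (not isolated)
Conditions: iPrMgCl·LiCl, THF, −40 → −20 °C; B(OMe)3, −40 → 0 °C; H2O2 (30 %), AcOH, 0 °C → rt
Reagents that add atoms: hydrogen peroxide, OO
Why: Iodine–magnesium exchange is far faster than bromine–magnesium exchange at low temperature and is helped here by the two oxygens flanking C2; the aryl nucleophile is trapped on boron and the boronate is oxidized with 1,2-shift of the aryl group from boron to oxygen. The acidic peroxide medium avoids base-induced protodeboronation and keeps 13 un-ionized, so the hydroxyl cannot attack C2'.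

Step 8
Reactants: 13 2-(2,4-dibromophenoxy)-6-methoxyphenol
Product: 14 3,4,5-tribromo-2-(2,4-dibromophenoxy)-6-methoxyphenol
Conditions: Br2 (slightly more than 3 equiv), AcOH, 20 → 40 °C, dark
Reagents that add atoms: bromine, BrBr
Why: Electrophilic aromatic bromination, first at C5 para to the hydroxyl, then at C4 and C6, each ortho to one ether oxygen and para to the other; ring B has only C6' left, carries two deactivating bromines and shares its single oxygen with ring A, so it should stay at two bromines if the amount of Br2 is metered.

## Compound list

1 | 2,4-dibromo-1-iodobenzene | Brc1ccc(I)c(Br)c1 | starting material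
2 | 2,4-dibromo-1-(diacetoxyiodo)benzene | CC(=O)OI(OC(C)=O)c1ccc(Br)cc1Br | intermediate
3 | cyclohexane-1,3-dione | O=C1CCCC(=O)C1 | starting material
4 | 2-[(2,4-dibromophenyl)iodonio]-3-oxocyclohex-1-en-1-olate | O=C1CCCC([O-])=C1[I+]c1ccc(Br)cc1Br | intermediate
5 | 3-(2,4-dibromophenoxy)-2-iodocyclohex-2-en-1-one | O=C1CCCC(Oc2ccc(Br)cc2Br)=C1I | intermediate
6 | 3-(2,4-dibromophenoxy)-2-iodo-6-(phenylselanyl)cyclohex-2-en-1-one, racemic | O=C1C([Se]c2ccccc2)CCC(Oc2ccc(Br)cc2Br)=C1I | intermediate
7 | 3-(2,4-dibromophenoxy)-2-iodo-6-(phenylseleninyl)cyclohex-2-en-1-one, mixture of stereoisomers, formed and consumed in step 5 | O=C1C([Se](=O)c2ccccc2)CCC(Oc2ccc(Br)cc2Br)=C1I | intermediate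
8 | 3-(2,4-dibromophenoxy)-2-iodocyclohexa-2,5-dien-1-one, formed and consumed in step 5 | O=C1C=CCC(Oc2ccc(Br)cc2Br)=C1I | intermediate
9 | 3-(2,4-dibromophenoxy)-2-iodophenol | Oc1cccc(Oc2ccc(Br)cc2Br)c1I | intermediate
10 | 2,4-dibromo-1-(2-iodo-3-methoxyphenoxy)benzene | COc1cccc(Oc2ccc(Br)cc2Br)c1I | intermediate
11 | [2-(2,4-dibromophenoxy)-6-methoxyphenyl]magnesium chloride, as its LiCl complex, formed and consumed in step 7 | COc1cccc(Oc2ccc(Br)cc2Br)c1[Mg]Cl | intermediate
12 | dimethyl [2-(2,4-dibromophenoxy)-6-methoxyphenyl]boronate, formed and consumed in step 7 | COB(OC)c1c(OC)cccc1Oc1ccc(Br)cc1Br | intermediate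
13 | 2-(2,4-dibromophenoxy)-6-methoxyphenol | COc1cccc(Oc2ccc(Br)cc2Br)c1O | intermediate
14 | 3,4,5-tribromo-2-(2,4-dibromophenoxy)-6-methoxyphenol | COc1c(O)c(Oc2ccc(Br)cc2Br)c(Br)c(Br)c1Br | target

## Step count and least certain steps

Total step count: 8. Longest linear sequence: 8 steps, from 1 to 14; dione 3 enters at step 2.

Step 3 (key step).
- What may go wrong: thermal fragmentation of the ylide with loss of the aryl iodide may outrun the aryl shift. The ylide of the unsubstituted dione is less robust than its 5,5-dimethyl analogue, and the ortho bromine crowds the five-membered transition state.
- Fallback: set out from 3 and build 5 without an aryl transfer. (COCl)2 with catalytic DMF in CH2Cl2 should convert 3 into 3-chlorocyclohex-2-en-1-one F1, a vinylogous acid chloride. Addition–elimination of commercial 2,4-dibromophenol with K2CO3 in DMF at room temperature should give 3-(2,4-dibromophenoxy)cyclohex-2-en-1-one F2. α-Iodination of this vinylogous ester with I2 and pyridine in CH2Cl2 places iodine on C2 and comes back to the route at 5. The ether bond is then formed at an sp2 carbon of ring A by an external phenoxide under mild base, at the cost of one more step.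

Step 4.
- What may go wrong: the amide base or the enolate may add to C3 and expel 2,4-dibromophenoxide, because the aryloxy enone is a vinylogous aryl ester; double selenenylation is a lesser concern.
- Fallback: set out from 5 and avoid strong base and selenium. Soft enolization with TBSOTf and Et3N in CH2Cl2 at 0 °C should give tert-butyl{[5-(2,4-dibromophenoxy)-6-iodocyclohexa-1,5-dien-1-yl]oxy}dimethylsilane F3. This is a cyclohexa-1,3-diene that DDQ should aromatize at room temperature by hydride abstraction and proton loss to tert-butyl[3-(2,4-dibromophenoxy)-2-iodophenoxy]dimethylsilane F4. The regioisomeric dienol ether from deprotonation at C4 would give the same arene. Bu4NF in THF then frees the phenol and comes back to the route at 9, so steps 4 and 5 are both replaced.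

Step 7.
- What may go wrong: protodeboronation or incomplete borylation at the carbon flanked by two oxygens, so that C2 ends up bearing hydrogen; exchange at a C–Br bond if the mixture warms before the borate is added.
- Fallback: set out from 10 and form the C–O bond directly on the carbanion. After the same exchange to 11, bis(trimethylsilyl) peroxide in THF at −40 → 0 °C should transfer oxygen to give [2-(2,4-dibromophenoxy)-6-methoxyphenoxy]trimethylsilane F5. Dilute aqueous acid on work-up hydrolyses it and comes back to the route at 13. A hydroxylation of 10 with CuI and hydroxide is not proposed, because its hot basic medium would let the phenoxide of 13 close onto C2'.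

Step 8.
- What may go wrong: after two bromines are in place ring A is much less reactive, so the third bromination may slow until attack at C6' of ring B or oxidation of the phenol competes.
- Fallback: set out from 9 and place the bromines in two stages, each under the direction of a free hydroxyl. NBS (2 equiv) in MeCN at 0 °C should brominate C4 and C6, para and ortho to the C1 hydroxyl, giving 4,6-dibromo-3-(2,4-dibromophenoxy)-2-iodophenol F6. MeI and K2CO3 in DMF give 1,5-dibromo-2-(2,4-dibromophenoxy)-3-iodo-4-methoxybenzene F7. The sequence of step 7, run at −78 → −40 °C, gives 3,5-dibromo-2-(2,4-dibromophenoxy)-6-methoxyphenol F8. One equivalent of Br2 in AcOH then brominates C5, para to the new hydroxyl, and comes back to the route at 14. The price is one more step, an exchange that must distinguish iodine from four bromines, and the need to keep the first bromination cold so that ipso attack at the iodine-bearing C2 does not set in.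

## Further compounds

F1 | step 3 | 3-chlorocyclohex-2-en-1-one | O=C1CCCC(Cl)=C1
F2 | step 3 | 3-(2,4-dibromophenoxy)cyclohex-2-en-1-one | O=C1CCCC(Oc2ccc(Br)cc2Br)=C1
F3 | step 4 | tert-butyl{[5-(2,4-dibromophenoxy)-6-iodocyclohexa-1,5-dien-1-yl]oxy}dimethylsilane | CC(C)(C)[Si](C)(C)OC1=CCCC(Oc2ccc(Br)cc2Br)=C1I
F4 | step 4 | tert-butyl[3-(2,4-dibromophenoxy)-2-iodophenoxy]dimethylsilane | CC(C)(C)[Si](C)(C)Oc1cccc(Oc2ccc(Br)cc2Br)c1I
F5 | step 7 | [2-(2,4-dibromophenoxy)-6-methoxyphenoxy]trimethylsilane | COc1cccc(Oc2ccc(Br)cc2Br)c1O[Si](C)(C)C
F6 | step 8 | 4,6-dibromo-3-(2,4-dibromophenoxy)-2-iodophenol | Oc1c(Br)cc(Br)c(Oc2ccc(Br)cc2Br)c1I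
F7 | step 8 | 1,5-dibromo-2-(2,4-dibromophenoxy)-3-iodo-4-methoxybenzene | COc1c(Br)cc(Br)c(Oc2ccc(Br)cc2Br)c1I
F8 | step 8 | 3,5-dibromo-2-(2,4-dibromophenoxy)-6-methoxyphenol | COc1c(Br)cc(Br)c(Oc2ccc(Br)cc2Br)c1O
A1 | alternative 1 | 1-(2,4-dibromophenoxy)-3-methoxypropan-2-one | COCC(=O)COc1ccc(Br)cc1Br
A2 | alternative 1 | 2-bromopropanedial | O=CC(Br)C=O
A3 | alternative 1 | 4-bromo-2-(2,4-dibromophenoxy)-6-methoxyphenol | COc1cc(Br)cc(Oc2ccc(Br)cc2Br)c1O
A4 | alternative 1 | 2,4-dibromophenol | Oc1ccc(Br)cc1Br
A5 | alternative 2 | 1-(ethynyloxy)-3-methoxy-2-(methoxymethoxy)benzene | C#COc1cccc(OC)c1OCOC
A6 | alternative 2 | 3,5-dibromo-2H-pyran-2-one | O=c1occ(Br)cc1Br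
A7 | alternative 2 | 2,4-dibromo-1-[3-methoxy-2-(methoxymethoxy)phenoxy]benzene | COCOc1c(OC)cccc1Oc1ccc(Br)cc1Br
A8 | alternative 3 | 2-fluoro-6-methoxybenzaldehyde | COc1cccc(F)c1C=O
A9 | alternative 3 | 2-(2,4-dibromophenoxy)-6-methoxybenzaldehyde | COc1cccc(Oc2ccc(Br)cc2Br)c1C=O
A10 | alternative 3 | 2-(2,4-dibromophenoxy)-6-methoxyphenol | COc1cccc(Oc2ccc(Br)cc2Br)c1O
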